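## Analysis of the target

The target is a 6-5-4 tricycle. Cyclohexene ring A (C1, C2, C3, C4, C5, C10) is fused along C5–C10 to cyclopentane ring B (C5, C6, C7, C9, C10), which carries the cis-fused beta-lactone ring C (C7, C8, O, C9). C11 is the CH2O carbon on C1, and C1'–C6' are the carbons of the 1,3,3-trimethylcyclohexyl group (C1' quaternary, C3' the C(CH3)2 carbon). These labels, not IUPAC locants, are used throughout.

The only alkene, C4=C5, is tetrasubstituted, endocyclic in ring A and exocyclic to ring B, and C4 carries the quaternary carbon C1'. Four stereocentres are contiguous (1S, 10R, 9S, 7R): the C11 arm on C1 is trans to C9 on C10, and the lactone (O on C9, C8 on C7) lies on the face of ring B that carries H-10, away from the C1 branch. The fifth, C1' (S), is a remote all-carbon quaternary centre whose two ring branches differ only in where the gem-dimethyl group sits (C2' side versus C6' side), so the core cannot control it and it cannot control the core.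

Sensitive groups are the beta-lactone (an acylating agent, opened by nucleophiles and bases), a second ester that must be told apart from it, the C10–H (allylic, and epimerisable in any carbonyl precursor) and an alkene that can slip into conjugation when C9 is a carbonyl. The hard part is the C4–C1' bond, which joins a fully substituted sp2 carbon to a quaternary stereocentre beside a gem-dimethyl group, and the need to tie the configuration of C1' to that of the core.

The feature that invites the key move is that C1' is an allylic quaternary carbon on C4 with C5 as its neighbour. With oxygen on C5 and an alkene at C5'=C6', the atoms O–C5–C4–C1'–C6'=C5' are those of the product of a [3,3] shift of an allyl vinyl ether, in which an easily set C5'–O stereocentre is traded for C1'.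

## Retrosynthetic reasoning

The butanoate C11–O acyl bond of 21 is cut first, giving alcohol 20. Keeping the second ester for the last step means that no step has to distinguish two esters, and acylation of a primary alcohol beside a beta-lactone needs only an acyl chloride and a weak base.

Alcohol 20 is traced to benzyl ether 19, which still has the C5'=C6' alkene. One hydrogenation should remove the benzyl group and saturate the disubstituted ring alkene, while the tetrasubstituted C4=C5 alkene is too hindered to react.

Rings B and C of 19 are opened together by cutting C7–C9 and C8–O, which gives aldehyde acid 18. The forward aldol-lactonization must close the five-membered ring, make the lactone cis and place it on the face away from the C1 branch. The cut is made here so that the strained ring is formed late and from an acid.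

C9 is a one-carbon unit on C10. Acid 18 comes from tert-butyl ester 17, and 17 from ketone 14 through spiro-epoxide 15 (C9–C10 cut). C10 is alpha to the aldehyde in 17, so its configuration is set by equilibration to the isomer trans to the C11 arm.

The C5–C6 bond of 14 is cut between enol triflate 12 and zinc reagent 13. The oxygen on C5 is the handle left by the key step, and 13 delivers C6, C7 and C8 with C8 at the carboxyl level.

The C1–C11 bond of 12 is cut next. C1 is alpha to the C10 ketone, the only activated sp3 position of ring A, and it is the one core stereocentre that needs outside control, since C10, C9 and C7 follow from it. Auxiliary 8 on the ketone of 7 (hydrazone 9, alkylated hydrazone 11) provides that control. C1 is installed after the key step because a C1-substituted 1,2-diketone would enolise towards C1 and lose the centre.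

Triflate 7 is the sulfonate of diosphenol 6, and in 6 the C4–C1' bond is cut by a retro-[3,3] shift to ether 4. This is the key disconnection. No tertiary organometallic can carry C1' as a stereocentre, whereas a sigmatropic shift forms the hindered bond within one molecule and relays chirality from C5'. The diosphenol is chosen over a ketone or a 1,3-diketone because its product keeps oxygen on C5 (for C6) and a carbonyl on C10 (for C9 and for activating C1), and leaves no oxygen on C3.

Ether 4 is cut at C5'–O into allylic alcohol 2 and diketone 3 (etherification with inversion), and 2 comes from enone 1 by catalytic asymmetric reduction. The precursor of the key step is thus two steps from two commercial compounds.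

## Alternatives that were turned down

Alternative 1: the textbook cut, a retro-Diels–Alder of ring A (C1–C10 and C2–C3). The forward key step is a [4+2] cycloaddition of diene A1, a 1-vinylcyclopentene that already carries ring C and the cyclohexyl group on C4, with an acrylic dienophile to give aldehyde A2. It was turned down for three reasons:
- The cycloaddition gives no handle on C1'. A1 must already hold that centre on an sp2 carbon, so the hardest problem is only moved into the synthesis of the diene, at the cost of extra homologation steps.
- The endo rule places C11 cis to C9 (A2), the wrong relative configuration, so an epimerisation beside a beta-lactone would follow.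
- Facial selectivity would rest on a small, flat lactone.

Alternative 2: cut C4–C1' by 1,2-addition. The forward key step is addition of allylzinc reagent A5 through its tertiary terminus to the C4 ketone A3, giving carbinol A4, then dehydration and hydrogenation. It is convergent and is the cut most chemists would draw for this bond. It was turned down because the allylmetal is configurationally mobile and the new centre C1' lies four bonds from the nearest core stereocentre. Both C1' epimers would form in similar amounts, and they differ only in the position of a remote gem-dimethyl group. The dehydration could also go towards C3 or C5 without control.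

Alternative 3: cut both rings A and B around a C4–C5 alkyne. The forward sequence is a copper-catalysed asymmetric conjugate addition of a methyl nucleophile to enynone A6, removal of the ketone to give alkyne A7, elaboration to an enyne, and a (2+2+2) cycloaddition with a simple alkene partner under a zerovalent nickel or monovalent rhodium catalyst. It was turned down for three reasons:
- The conjugate addition is slowed by the syn-axial methyl group of the enone and competes with 1,6-addition.
- The metallacycle of a (2+2+2) reaction on an alkyne with a tert-alkyl substituent is prone to beta-hydride elimination instead of ring closure.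
- The C7 and C9 centres would have to be built first in an open chain, so the route has two uncertain steps and more steps overall.

Key step: step 3

Assumption: the usual sense of induction is taken for the two reagent-controlled steps (CBS reduction in step 1, RAMP-hydrazone alkylation in step 6); should either be reversed on these substrates, the mirror-image catalyst or auxiliary is used and nothing else changes.

## Route

Step 1
Reactants: 1 isophorone
Product: 2 (R)-isophorol [(1R)-3,5,5-trimethylcyclohex-2-en-1-ol]
Conditions: (S)-2-methyl-CBS-oxazaborolidine (10 mol %), BH3·SMe2, THF, −20 °C; MeOH quench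
Reagents that add atoms: none
Why: CBS reduction of an enone; the alkenyl branch acts as the large group, so the (S)-catalyst should deliver hydride to give the (R)-carbinol at C5', and borane reduces 1,2.

Step 2
Reactants: 2 (R)-isophorol; 3 cyclohexane-1,2-dione
Product: 4 2-{[(1S)-3,5,5-trimethylcyclohex-2-en-1-yl]oxy}cyclohex-2-en-1-one
Conditions: PPh3, DIAD, THF, 0 °C to rt
Reagents that add atoms: none
Why: Mitsunobu etherification; the enol of 3 (an acidic diosphenol) is O-alkylated by the oxyphosphonium salt of 2 in an SN2 step, so C5' is inverted to S, and attack at the tertiary alkene terminus is disfavoured by the gem-dimethyl group.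

Step 3
Reactants: 4 isophoryl diosphenol ether
Product: 6 2-hydroxy-3-[(1R)-1,5,5-trimethylcyclohex-2-en-1-yl]cyclohex-2-en-1-one, via alpha-diketone 5 (not isolated)
Conditions: degassed toluene (0.05 M), 120 °C, sealed tube
Reagents that add atoms: none
Why: Aliphatic Claisen ([3,3]-sigmatropic) rearrangement of a diosphenol allyl ether, a reaction type known to forge bonds to quaternary carbons and to relay chirality from cycloalkenyl ethers. The six reacting atoms are C4=C5–O–C5'–C6'=C1'; in one concerted suprafacial shift the C5'–O bond breaks, the C4–C1' bond forms and the ring alkene moves to C5'=C6'. No ring is closed: the step joins the two six-membered rings through the most hindered bond of the target. C1' is the only new stereocentre that survives, and it is fixed by the C5' centre of 4 alone, because in a cyclohexenyl ether the new bond must form on the ring face from which oxygen leaves (1,3-chirality transfer), while chair or boat geometry only affects C4, which is lost when 5 enolises to 6. The driving force is the C=O bond of 5 and then the conjugated, hydrogen-bonded diosphenol 6, whose enol double bond is already the C4=C5 alkene of the target. The step needs the concerted path to outrun ionisation of the allylic ether and elimination to a cyclohexadiene, which a non-polar solvent, neutral glass and moderate temperature should secure. The syn-axial methyl group on C3' slows bond formation at C1', which is why the diosphenol variant, with its early and congestion-tolerant transition state, is chosen. Enolisation of 5 towards C4 and not towards C1 is expected because it gives the tetrasubstituted conjugated enol.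

Step 4
Reactants: 6 diosphenol
Product: 7 (R)-6-oxo-2-(1,5,5-trimethylcyclohex-2-en-1-yl)cyclohex-1-en-1-yl trifluoromethanesulfonate
Conditions: Tf2O, pyridine, CH2Cl2, −78 to 0 °C
Reagents that add atoms: trifluoromethanesulfonic anhydride, O=S(=O)(OS(=O)(=O)C(F)(F)F)C(F)(F)F
Why: O-Sulfonylation of the enol of a diosphenol; it fixes the C4=C5 alkene and turns the C5 oxygen into a leaving group for cross-coupling.

Step 5
Reactants: 7 enol triflate; 8 RAMP [(2R)-1-amino-2-(methoxymethyl)pyrrolidine]
Product: 9 RAMP hydrazone of 7
Conditions: TsOH·H2O (2 mol %), cyclohexane, 4 Å molecular sieves, 60 °C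
Reagents that add atoms: none
Why: Hydrazone formation (RAMP/SAMP method); the amino group should settle on the C1 side, away from the substituted C5, and no stereocentre is touched.

Step 6
Reactants: 9 RAMP hydrazone
Product: 11 RAMP hydrazone carrying CH2OCH2Ph on C1 (1S), via lithium azaenolate 10 (not isolated)
Conditions: LiN(iPr)2 (LDA), THF, 0 °C; then BnOCH2Cl, −100 to −78 °C
Reagents that add atoms: benzyl chloromethyl ether, ClCOCc1ccccc1
Why: Auxiliary-controlled alpha-alkylation of a chiral hydrazone; LDA removes a C1 proton (the only sp3 alpha position), and the chelated azaenolate 10 is alkylated on the face left open by the methoxymethyl arm, which for RAMP should give the C1 configuration of the target. The enol triflate should tolerate the amide base at these temperatures.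

Step 7
Reactants: 11 alkylated hydrazone
Product: 12 (5R)-5-[(benzyloxy)methyl]-6-oxo-2-[(1R)-1,5,5-trimethylcyclohex-2-en-1-yl]cyclohex-1-en-1-yl trifluoromethanesulfonate
Conditions: saturated aqueous oxalic acid, Et2O, rt
Reagents that add atoms: water, O
Why: Mild two-phase hydrolysis of the hydrazone, a method known not to epimerise the alpha centre; the auxiliary is recovered from the aqueous phase. C1 is R in 12 only because the CIP priorities change; the spatial arrangement is that of 11.

Step 8
Reactants: 12 enol triflate; 13 (3-tert-butoxy-3-oxopropyl)zinc bromide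
Product: 14 tert-butyl 3-{(5R)-5-[(benzyloxy)methyl]-6-oxo-2-[(1R)-1,5,5-trimethylcyclohex-2-en-1-yl]cyclohex-1-en-1-yl}propanoate
Conditions: Pd(OAc)2 (5 mol %), SPhos (10 mol %), THF, rt to 45 °C
Reagents that add atoms: none
Why: Negishi coupling of an enol triflate with an alkylzinc halide forms C5–C6; the weakly basic zinc reagent leaves the epimerisable C1–H and the ketone alone, and a bulky biarylphosphine is chosen because C5 sits beside the tert-alkyl group on C4.

Step 9
Reactants: 14 enone ester
Product: 15 spiro-epoxide at C10 [tert-butyl 3-{(4R)-4-[(benzyloxy)methyl]-7-[(1R)-1,5,5-trimethylcyclohex-2-en-1-yl]-1-oxaspiro[2.5]oct-7-en-8-yl}propanoate]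
Conditions: Me3S+ I−, n-BuLi, THF, −10 °C; then 14, −10 to 0 °C
Reagents that add atoms: trimethylsulfonium iodide, C[S+](C)C.[I-]
Why: Corey–Chaykovsky epoxidation; dimethylsulfonium methylide adds 1,2 to the enone carbonyl and brings in C9, and as a weak base it should neither epimerise C1 nor touch the ester. The configuration at C10 does not matter here because step 10 erases it.

Step 10
Reactants: 15 spiro-epoxide
Product: 17 tert-butyl 3-{(5S,6R)-5-[(benzyloxy)methyl]-6-formyl-2-[(1R)-1,5,5-trimethylcyclohex-2-en-1-yl]cyclohex-1-en-1-yl}propanoate, via aldehyde epimer mixture 16 (not isolated)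
Conditions: BF3·OEt2 (0.2 equiv), CH2Cl2, −78 °C; then Et3N (0.3 equiv), CH2Cl2, rt
Reagents that add atoms: none
Why: Meinwald rearrangement; the Lewis acid opens the epoxide at C10 (tertiary and allylic) and a 1,2-hydride shift from C9 gives aldehyde 16 as a mixture at C10. Amine-mediated enolisation then equilibrates C10 to the isomer with the formyl group trans to the C11 arm (both pseudo-equatorial), which sets C10 as R.

Step 11
Reactants: 17 aldehyde ester
Product: 18 3-{(5S,6R)-5-[(benzyloxy)methyl]-6-formyl-2-[(1R)-1,5,5-trimethylcyclohex-2-en-1-yl]cyclohex-1-en-1-yl}propanoic acid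
Conditions: CF3CO2H–CH2Cl2 (1:4), 0 °C
Reagents that add atoms: none
Why: Acidolysis of the tert-butyl ester with loss of 2-methylpropene; the benzyl ether, the aldehyde and both alkenes should survive short, cold exposure.

Step 12
Reactants: 18 aldehyde acid
Product: 19 tricyclic beta-lactone benzyl ether (1S,7R,9S,10R; C1' R; C5'=C6' alkene still present)
Conditions: 2-bromo-1-ethylpyridinium tetrafluoroborate, 4-pyrrolidinopyridine, i-Pr2NEt, CH2Cl2, rt, slow addition of 18
Reagents that add atoms: none
Why: Nucleophile-catalysed aldol-lactonization; the acid is activated by the pyridinium salt and passed to 4-pyrrolidinopyridine, the resulting ammonium enolate adds to the aldehyde (C7–C9, ring B) and the aldolate closes the beta-lactone (O–C8, ring C), which can only be cis-fused. The new bonds should form on the face of C9 away from the C1 branch of C10, which places the lactone syn to H-10 (7R,9S).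

Step 13
Reactants: 19 benzyl ether
Product: 20 primary alcohol (1S,7R,9S,10R) with the saturated (1S)-1,3,3-trimethylcyclohexyl group
Conditions: H2 (1 atm), Pd/C (10 wt % Pd), EtOAc, rt
Reagents that add atoms: none
Why: Heterogeneous hydrogenation; hydrogenolysis of the benzyl ether and saturation of the disubstituted C5'=C6' alkene in one operation, while the tetrasubstituted C4=C5 alkene and the beta-lactone should be inert under neutral conditions. C1' becomes S only through the change in CIP priorities.

Step 14
Reactants: 20 primary alcohol
Product: 21 target
Conditions: butyryl chloride, pyridine, CH2Cl2, −20 to 0 °C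
Reagents that add atoms: butyryl chloride, CCCC(=O)Cl
Why: Acylation of the primary alcohol with an acyl chloride and a weak base; no nucleophilic acylation catalyst is used, so the beta-lactone should not be opened.

## Compound list

1 | isophorone (3,5,5-trimethylcyclohex-2-en-1-one) | CC1=CC(=O)CC(C)(C)C1 | starting material
2 | (R)-isophorol, (1R)-3,5,5-trimethylcyclohex-2-en-1-ol | O[C@H]1C=C(C)CC(C)(C)C1 | intermediate
3 | cyclohexane-1,2-dione | O=C1CCCCC1=O | starting material
4 | 2-{[(1S)-3,5,5-trimethylcyclohex-2-en-1-yl]oxy}cyclohex-2-en-1-one | O=C1CCCC=C1O[C@@H]1C=C(C)CC(C)(C)C1 | intermediate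
5 | 3-[(1R)-1,5,5-trimethylcyclohex-2-en-1-yl]cyclohexane-1,2-dione (both C4 epimers) | O=C1CCCC([C@@]2(C)C=CCC(C)(C)C2)C1=O | intermediate (not isolated)
6 | 2-hydroxy-3-[(1R)-1,5,5-trimethylcyclohex-2-en-1-yl]cyclohex-2-en-1-one | O=C1CCCC([C@@]2(C)C=CCC(C)(C)C2)=C1O | intermediate
7 | (R)-6-oxo-2-(1,5,5-trimethylcyclohex-2-en-1-yl)cyclohex-1-en-1-yl trifluoromethanesulfonate | O=C1CCCC([C@@]2(C)C=CCC(C)(C)C2)=C1OS(=O)(=O)C(F)(F)F | intermediate
8 | RAMP, (2R)-1-amino-2-(methoxymethyl)pyrrolidine | COC[C@H]1CCCN1N | starting material
9 | RAMP hydrazone of 7 (amino group syn to C1) | COC[C@H]1CCCN1/N=C1\CCCC([C@@]2(C)C=CCC(C)(C)C2)=C1OS(=O)(=O)C(F)(F)F | intermediate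
10 | lithium azaenolate of 9 (C10=C1 double bond, lithium on nitrogen) | COC[C@H]1CCCN1N([Li])C1=CCCC([C@@]2(C)C=CCC(C)(C)C2)=C1OS(=O)(=O)C(F)(F)F | intermediate (not isolated)
11 | RAMP hydrazone of 12, with (1S)-CH2OCH2Ph on C1 | COC[C@H]1CCCN1/N=C1\[C@@H](COCc2ccccc2)CCC([C@@]2(C)C=CCC(C)(C)C2)=C1OS(=O)(=O)C(F)(F)F | intermediate
12 | (5R)-5-[(benzyloxy)methyl]-6-oxo-2-[(1R)-1,5,5-trimethylcyclohex-2-en-1-yl]cyclohex-1-en-1-yl trifluoromethanesulfonate | O=C1[C@@H](COCc2ccccc2)CCC([C@@]2(C)C=CCC(C)(C)C2)=C1OS(=O)(=O)C(F)(F)F | intermediate
13 | (3-tert-butoxy-3-oxopropyl)zinc bromide | CC(C)(C)OC(=O)CC[Zn]Br | starting material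
14 | tert-butyl 3-{(5R)-5-[(benzyloxy)methyl]-6-oxo-2-[(1R)-1,5,5-trimethylcyclohex-2-en-1-yl]cyclohex-1-en-1-yl}propanoate | O=C1[C@@H](COCc2ccccc2)CCC([C@@]2(C)C=CCC(C)(C)C2)=C1CCC(=O)OC(C)(C)C | intermediate
15 | tert-butyl 3-{(4R)-4-[(benzyloxy)methyl]-7-[(1R)-1,5,5-trimethylcyclohex-2-en-1-yl]-1-oxaspiro[2.5]oct-7-en-8-yl}propanoate (both configurations at the spiro carbon) | C1OC12[C@@H](COCc3ccccc3)CCC([C@@]3(C)C=CCC(C)(C)C3)=C2CCC(=O)OC(C)(C)C | intermediate
16 | tert-butyl 3-{(5S)-5-[(benzyloxy)methyl]-6-formyl-2-[(1R)-1,5,5-trimethylcyclohex-2-en-1-yl]cyclohex-1-en-1-yl}propanoate (both C10 epimers) | O=CC1[C@@H](COCc2ccccc2)CCC([C@@]2(C)C=CCC(C)(C)C2)=C1CCC(=O)OC(C)(C)C | intermediate (not isolated)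
17 | tert-butyl 3-{(5S,6R)-5-[(benzyloxy)methyl]-6-formyl-2-[(1R)-1,5,5-trimethylcyclohex-2-en-1-yl]cyclohex-1-en-1-yl}propanoate | O=C[C@@H]1[C@@H](COCc2ccccc2)CCC([C@@]2(C)C=CCC(C)(C)C2)=C1CCC(=O)OC(C)(C)C | intermediate
18 | 3-{(5S,6R)-5-[(benzyloxy)methyl]-6-formyl-2-[(1R)-1,5,5-trimethylcyclohex-2-en-1-yl]cyclohex-1-en-1-yl}propanoic acid | O=C[C@@H]1[C@@H](COCc2ccccc2)CCC([C@@]2(C)C=CCC(C)(C)C2)=C1CCC(=O)O | intermediate
19 | tricyclic beta-lactone with C11 benzyl ether (1S,7R,9S,10R) and (1R)-1,5,5-trimethylcyclohex-2-en-1-yl on C4 | c1ccccc1COC[C@H]1CCC([C@@]2(C)C=CCC(C)(C)C2)=C2C[C@H]3C(=O)O[C@H]3[C@@H]21 | intermediate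
20 | tricyclic beta-lactone with free C11 alcohol (1S,7R,9S,10R) and (1S)-1,3,3-trimethylcyclohexyl on C4 | OC[C@H]1CCC([C@@]2(C)CCCC(C)(C)C2)=C2C[C@H]3C(=O)O[C@H]3[C@@H]21 | intermediate
21 | butanoate of 20 | CCCC(=O)OC[C@H]1CCC([C@@]2(C)CCCC(C)(C)C2)=C2C[C@H]3C(=O)O[C@H]3[C@@H]21 | target

## Step count and least certain steps

Total step count: 14. Longest linear sequence: 14 steps, from 1; compounds 3, 8 and 13 are bought.

Step 3 (key step). The process most likely to go wrong is heterolysis of the allylic C5'–O bond in competition with the concerted shift. The diosphenolate is a good leaving group and the cation would be allylic with a tertiary terminus, so ionisation would erode the chirality transfer or end in elimination. The syn-axial methyl group on C3' may also slow the shift. The fallback builds C1' on a smaller ketene acetal that has no leaving-group character and closes ring A afterwards. It sets out from 1 and comes back at 6.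
- 1 is reduced with the mirror-image CBS catalyst to (S)-isophorol F1.
- Johnson–Claisen rearrangement of F1 with triethyl orthoacetate (propionic acid cat., 140 °C) should give ester F2 with the same face-to-face transfer.
- The lithium enolate of F2 is alkylated with ethyl 4-bromobutanoate to diester F3.
- Acyloin condensation (Na, Me3SiCl, toluene) closes ring A as the bis(silyl) enediol ether F4.
- Br2 in CH2Cl2 oxidises F4 to diketone 5, which enolises to 6.

Step 2. The oxyphosphonium salt of a tertiary-stabilised allylic alcohol may ionise before SN2 displacement, which would lower the enantiomeric purity of 4 or give the diene by elimination. The fallback forms the ether without breaking the carbinol C–O bond. It sets out from 1 and comes back at 4: (S)-isophorol F1 is coupled with 2-iodocyclohex-2-en-1-one F5 under CuI, 3,4,7,8-tetramethyl-1,10-phenanthroline and Cs2CO3 in toluene at 80 °C (C–O cross-coupling with retention at C5').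

Step 8. Transmetalation and reductive elimination at C5 may be slow because C5 sits cis to the tert-alkyl group on C4, and reduction of the triflate or slow epimerisation at C1 could take over. The fallback replaces the sp3 transmetalation by an alkene insertion. It sets out from 12 and comes back at 14: Heck reaction with tert-butyl acrylate (Pd(OAc)2, PPh3, Et3N, DMF, 70 °C) should give dienoate F6, whose acrylate double bond alone is reduced with [(Ph3P)CuH]6, the enone beta carbon C4 being fully substituted.

Step 10. The allylic cation may lose a proton instead of accepting hydride, and during the equilibration the C4=C5 alkene may migrate into conjugation with the aldehyde. The fallback avoids the cation. It sets out from 14 and comes back at 17: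
- Takai–Lombardo methylenation (Zn, CH2Br2, TiCl4) gives diene F7.
- Hydroboration of the exocyclic alkene with 9-BBN and oxidation with NaBO3·4H2O give primary alcohol F8.
- Dess–Martin oxidation and the same amine equilibration give 17.

Step 12. Facial selectivity in the aldol step may be poor, with the lactone forming on the face of ring B near the C1 branch. The amine base may also move the C4=C5 alkene into conjugation before cyclisation. The fallback separates ring closure, reduction and lactonisation. It sets out from 17 and comes back at 19:
- Oxidative esterification with pyridinium dichromate, (C5H5NH)2Cr2O7, and MeOH in DMF gives diester F9.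
- Dieckmann condensation (KOtBu, THF) closes ring B as beta-keto ester F10.
- NaBH4 should attack C9 from the face opposite to the C1 branch; equilibration of C7 with DBU then gives the trans hydroxy ester F11.
- CF3CO2H gives hydroxy acid F12.
- Mitsunobu lactonisation through hydroxyl activation (PPh3, DIAD) inverts C9 and gives 19.

## Further compounds

F1 | step 3 | (S)-isophorol, (1S)-3,5,5-trimethylcyclohex-2-en-1-ol | O[C@@H]1C=C(C)CC(C)(C)C1
F2 | step 3 | ethyl 2-[(1S)-1,5,5-trimethylcyclohex-2-en-1-yl]acetate | CCOC(=O)C[C@@]1(C)C=CCC(C)(C)C1
F3 | step 3 | diethyl 2-[(1R)-1,5,5-trimethylcyclohex-2-en-1-yl]hexanedioate (both C4 epimers) | CCOC(=O)CCCC(C(=O)OCC)[C@@]1(C)C=CCC(C)(C)C1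
F4 | step 3 | 1,2-bis(trimethylsilyloxy)-3-[(1R)-1,5,5-trimethylcyclohex-2-en-1-yl]cyclohex-1-ene | C[Si](C)(C)OC1=C(O[Si](C)(C)C)C([C@@]2(C)C=CCC(C)(C)C2)CCC1
F5 | step 2 | 2-iodocyclohex-2-en-1-one | O=C1CCCC=C1I
F6 | step 8 | tert-butyl (E)-3-{(5R)-5-[(benzyloxy)methyl]-6-oxo-2-[(1R)-1,5,5-trimethylcyclohex-2-en-1-yl]cyclohex-1-en-1-yl}prop-2-enoate | O=C1[C@@H](COCc2ccccc2)CCC([C@@]2(C)C=CCC(C)(C)C2)=C1/C=C/C(=O)OC(C)(C)C
F7 | step 10 | tert-butyl 3-{(5S)-5-[(benzyloxy)methyl]-6-methylidene-2-[(1R)-1,5,5-trimethylcyclohex-2-en-1-yl]cyclohex-1-en-1-yl}propanoate | C=C1[C@@H](COCc2ccccc2)CCC([C@@]2(C)C=CCC(C)(C)C2)=C1CCC(=O)OC(C)(C)C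
F8 | step 10 | tert-butyl 3-{(5S)-5-[(benzyloxy)methyl]-6-(hydroxymethyl)-2-[(1R)-1,5,5-trimethylcyclohex-2-en-1-yl]cyclohex-1-en-1-yl}propanoate (both C10 epimers) | OCC1[C@@H](COCc2ccccc2)CCC([C@@]2(C)C=CCC(C)(C)C2)=C1CCC(=O)OC(C)(C)C
F9 | step 12 | methyl (1R,6S)-6-[(benzyloxy)methyl]-2-(3-tert-butoxy-3-oxopropyl)-3-[(1R)-1,5,5-trimethylcyclohex-2-en-1-yl]cyclohex-2-ene-1-carboxylate | COC(=O)[C@@H]1[C@@H](COCc2ccccc2)CCC([C@@]2(C)C=CCC(C)(C)C2)=C1CCC(=O)OC(C)(C)C
F10 | step 12 | bicyclic beta-keto ester: rings A and B closed, C9 ketone, tert-butyl ester on C7 (1S,10R; C7 epimers) | c1ccccc1COC[C@H]1CCC([C@@]2(C)C=CCC(C)(C)C2)=C2CC(C(=O)OC(C)(C)C)C(=O)[C@@H]21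
F11 | step 12 | bicyclic trans beta-hydroxy ester: C9 hydroxyl cis to the C1 branch, tert-butyl ester on C7 on the opposite face | c1ccccc1COC[C@H]1CCC([C@@]2(C)C=CCC(C)(C)C2)=C2C[C@@H](C(=O)OC(C)(C)C)[C@H](O)[C@@H]21
F12 | step 12 | bicyclic trans beta-hydroxy acid corresponding to F11 | c1ccccc1COC[C@H]1CCC([C@@]2(C)C=CCC(C)(C)C2)=C2C[C@@H](C(=O)O)[C@H](O)[C@@H]21
A1 | alternative 1 | diene: cyclopentene-fused beta-lactone with a 1-[(1S)-1,3,3-trimethylcyclohexyl]vinyl group on C5 | C=C([C@@]1(C)CCCC(C)(C)C1)C1=C[C@@H]2OC(=O)[C@@H]2C1
A2 | alternative 1 | endo cycloadduct: tricyclic lactone with a C1 formyl group cis to C9 (C1 epimer of the target series) | O=C[C@@H]1CCC([C@@]2(C)CCCC(C)(C)C2)=C2C[C@H]3C(=O)O[C@H]3[C@@H]21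
A3 | alternative 2 | C4 ketone of the saturated tricyclic lactone with C11 benzyl ether (C5 unspecified) | O=C1CC[C@H](COCc2ccccc2)[C@H]2[C@@H]3OC(=O)[C@@H]3CC12
A4 | alternative 2 | tertiary C4 carbinol carrying the 1,5,5-trimethylcyclohex-2-en-1-yl group (C4 and C1' uncontrolled) | OC1(C2(C)C=CCC(C)(C)C2)CC[C@H](COCc2ccccc2)[C@H]2[C@@H]3OC(=O)[C@@H]3CC12
A5 | alternative 2 | (3,5,5-trimethylcyclohex-2-en-1-yl)zinc bromide | CC1=CC([Zn]Br)CC(C)(C)C1
A6 | alternative 3 | 5,5-dimethyl-3-[(trimethylsilyl)ethynyl]cyclohex-2-en-1-one | C[Si](C)(C)C#CC1=CC(=O)CC(C)(C)C1
A7 | alternative 3 | (1S)-1-ethynyl-1,3,3-trimethylcyclohexane | C#C[C@@]1(C)CCCC(C)(C)C1
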